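in all of them: left-handed substrate 0.050 M; right-handed substrate 0.050 M; coupling partner 0.125 M; free catalyst 1.2 mM

| run | racemization catalyst | impurity | temperature | remark | time |
|---|---|---|---|---|---|
| dawn | 1.2 mM | 1.4 mM | 89 °C | run made earlier |  |
| dusk | 1.2 mM | 2.2 mM | 97 °C | run made earlier |  |
| autumn | 2.4 mM | 1 mM | 89 °C | run made earlier |  |
| north-west | 1.2 mM | 1.0 mM | 85 °C |  | 25 d |
| east | 1.2 mM | 1.0 mM | 100 °C |  | 25 d |

| run | time / d | left-handed product / % | right-handed product / % |
|---|---|---|---|
| dawn | 3.00 | 20.1 | 13.2 |
| dawn | 8.00 | 18.7 | 15.6 |
| dawn | 15.0 | 17.3 | 16.9 |
| dawn | 25.0 | 17.7 | 16.7 |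
| dusk | 1.67 | 8.0 | 6.1 |
| dusk | 4.00 | 8.3 | 7.8 |
| dusk | 8.00 | 8.3 | 7.3 |
| dusk | 15.0 | 7.5 | 7.6 |
| autumn | 3.00 | 44.4 | 35.3 |
| autumn | 8.00 | 48.1 | 44.4 |
| autumn | 15.0 | 49.8 | 49.1 |
| autumn | 25.0 | 49.6 | 49.9 |

(each reading ± 0.5 percentage points)

- the flask with the highest share of left-handed product in all that became left-handed product or right-handed product ("all alike" if they lie within 1.5 percentage points) (north-west / east / all alike)
- share of left-handed product in all that became left-handed product or right-handed product, north-west
- share of left-handed product in all that became left-handed product or right-handed product, east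

- free catalyst is single-handed; left-handed substrate and right-handed substrate are mirror images of each other, charged as a racemate, each of them at the stated concentration
- candidate steps: coupling partner + free catalyst + left-handed substrate -> free catalyst + left-handed product; coupling partner + free catalyst + right-handed substrate -> free catalyst + right-handed product; left-handed substrate + racemization catalyst <-> right-handed substrate + racemization catalyst; free catalyst + impurity -> spent catalyst; left-handed product <-> right-handed product

At 89 °C the dawn run stopped near 34.4% of the charge, and at 97 °C the dusk run stopped near 15.1%. Each of these was charged with more impurity than free catalyst . The autumn run was charged with less and read 99.5% at its last reading.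

So I carried one quantity. The catalyst margin, free catalyst charged minus impurity charged, is 0.200 mM in north-west and in east. In both flasks impurity is the limiting reagent of the poisoning step. The autumn run had the same margin, 0.200 mM, though at 89 °C and with 2.4 mM of racemization catalyst, so I read the rate there.

Over its first 3.00 d the autumn run averaged 0.266 d⁻¹, as a fraction of the charge. From there up to 8.00 d it averaged 0.0256 d⁻¹, ten times slower. By the balance, free catalyst in the autumn run can fall by a factor of 6.00. At full conversion, coupling partner in that run falls by a factor of 5.00. The unconverted part of the autumn run, as read, still fell from 7.50% to 1.10% by 15.0 d.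

I therefore expected north-west and east to keep converting up to 25 d. In the dawn run the gap between the products shrank at 0.160 d⁻¹, as read from the readings. At that rate, read at 89 °C, a gap keeps 1.83% of itself over 25 d. So I expected both shares near even.

The forecast gave north-west 50.7%, east 50%, and all alike. One of its grounds was that “Both new flasks also keep 0.2 mM catalyst”.

The flasks gave 49.8% in north-west and 50.0% in east: all alike.

    coupling partner + free catalyst + left-handed substrate → free catalyst + left-handed product (k = 3640 M⁻² h⁻¹, Ea = 53.0 kJ mol⁻¹)
    coupling partner + free catalyst + right-handed substrate → free catalyst + right-handed product (k = 1760 M⁻² h⁻¹, Ea = 68.0 kJ mol⁻¹)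
    left-handed substrate + racemization catalyst ⇌ right-handed substrate + racemization catalyst, rate k3*[racemization catalyst]*[left-handed substrate] forward; the back reaction follows from the equilibrium constant (k = 3.63 M⁻¹ h⁻¹, Ea = 95.0 kJ mol⁻¹)
    free catalyst + impurity → spent catalyst (k = 1580 M⁻¹ h⁻¹, Ea = 77.0 kJ mol⁻¹)
    left-handed product ⇌ right-handed product (k = 0.0123 h⁻¹, Ea = 125 kJ mol⁻¹)
    (constants at 100 °C)

The margin was 16.7% of the free catalyst charged, and at 25.0 d north-west held free catalyst at 16.7% of that charge and east at 16.7%. The time asked in east was ten times the half-life of the slowest mode of that flask, 2.52 d at 25.0 d. A neighbour of east charged with 0.0025 M of impurity had a margin of −1.30 mM. At 25.0 d that neighbour held free catalyst at 0% and left-handed product at 6.16%.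

The numbers in the tables stem from a simulated flask for an exercise; the scatter is artificial.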